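## Retrosynthetic overview

- The target comes from late C15 allylic hydroxylation and O8 methacrylation of a 15‑deoxy, O8‑protected bicycle.
- Key step, both rings in one flask. A Z‑vinyl iodide (C5) adds to the C6 aldehyde in a Nozaki–Hiyama–Kishi reaction and closes the ten‑membered carbocycle first. The C6 chromium alkoxide then closes onto the C12 acrylate ester and forms the γ‑lactone second.
- C6–C7 comes from indium hydroxymethylation of a Z‑2‑(bromomethyl)enoate, which is made by cross‑metathesis of a C7 vinyl group.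
- C8–C9 comes from Brown Z‑γ‑alkoxyallylboration of a 2‑formyl enoate. This sets 8S,9S and differentiates O8 from O9.
- C1=C10 and C14 come from a Baylis–Hillman, bromide, oxidation sequence on a C1 aldehyde. C4=C5 comes from carbocupration of propyne followed by iodination.

Assumption: germacrane numbering is used (C6 lactone carbinol, C7 ring fusion, C8 methacrylate, C9 acetate, C10 bears CO2Me, C4 bears CH2OH). The SMILES is read as 6R,7S,8S,9S, with C3/C6 cis on C4=C5 and C2/C9 cis on C1=C10.

## Route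

Step 1
Reactants: 1 2-(2-bromoethyl)-1,3-dioxolane; 2 propyne
Product: 6 2-[(3Z)-4-iodo-3-methylbut-3-enyl]-1,3-dioxolane, via alkylmagnesium bromide 3 (not isolated), via alkylcopper 4 (not isolated), via Z-alkenylcopper 5 (not isolated)
Conditions: Mg, THF, 25 °C; CuBr·SMe2, Et2O/Me2S, −45 °C; 2 (excess), −25 °C, 3 h; I2, THF, −50 to 0 °C
Reagents that add atoms: iodine, [I][I]
Why: Normant carbocupration adds the alkylcopper syn across propyne with the alkyl group on the internal carbon, so copper ends cis to the new chain, and iodinolysis with retention fixes the ring‑cis (Z) C4=C5 geometry.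

Step 2
Reactants: 6 2-[(3Z)-4-iodo-3-methylbut-3-enyl]-1,3-dioxolane
Product: 7 (4Z)-5-iodo-4-methylpent-4-enal
Conditions: 1 M HCl, THF, 25 °C
Reagents that add atoms: water, O
Why: Acid‑catalysed acetal hydrolysis frees the C1 aldehyde and leaves the vinyl iodide untouched.

Step 3
Reactants: 7 (4Z)-5-iodo-4-methylpent-4-enal; 8 methyl acrylate
Product: 9 methyl (6Z)-3-hydroxy-7-iodo-6-methyl-2-methylidenehept-6-enoate (racemic carbinol)
Conditions: 8 (3 equiv), DABCO (0.5 equiv), dioxane/H2O 1:1, 25 °C, 48 h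
Reagents that add atoms: none
Why: The Morita–Baylis–Hillman reaction joins C1 to C10 and brings in C9 and C14, and the carbinol centre is lost in the next step so its configuration does not matter.

Step 4
Reactants: 9 methyl (6Z)-3-hydroxy-7-iodo-6-methyl-2-methylidenehept-6-enoate
Product: 10 methyl (2Z,6Z)-2-(bromomethyl)-7-iodo-6-methylhepta-2,6-dienoate
Conditions: PBr3, Et2O, 0 °C
Reagents that add atoms: phosphorus tribromide, BrP(Br)Br
Why: SN2′ bromination of a Baylis–Hillman alcohol gives the allyl bromide with the alkyl chain trans to the ester, which is the C1=C10 geometry of the target.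

Step 5
Reactants: 10 methyl (2Z,6Z)-2-(bromomethyl)-7-iodo-6-methylhepta-2,6-dienoate
Product: 11 methyl (2E,6Z)-2-formyl-7-iodo-6-methylhepta-2,6-dienoate
Conditions: NMO (3 equiv), NaHCO3, MeCN, 25 °C
Reagents that add atoms: N-methylmorpholine N-oxide, C[N+]1([O-])CCOCC1
Why: Kornblum‑type N‑oxide oxidation displaces the activated allylic bromide and eliminates to the C9 aldehyde without moving the olefin.

Step 6
Reactants: 12 allyl alcohol; 13 dimethoxymethane
Product: 14 3-(methoxymethoxy)prop-1-ene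
Conditions: 13 (solvent), LiBr (cat.), p-TsOH (cat.), 25 °C
Reagents that add atoms: none
Why: Acid‑catalysed acetal exchange driven by excess dimethoxymethane gives the allyl MOM ether without MOMCl.

Step 7
Reactants: 11 methyl (2E,6Z)-2-formyl-7-iodo-6-methylhepta-2,6-dienoate; 14 3-(methoxymethoxy)prop-1-ene
Product: 17 methyl (2E,6Z)-2-[(1S,2S)-1-hydroxy-2-(methoxymethoxy)but-3-enyl]-7-iodo-6-methylhepta-2,6-dienoate, via Z-alkoxyallyllithium 15 (not isolated), via Z-alkoxyallylborane 16 (not isolated)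
Conditions: 14, s-BuLi, THF, −78 °C; (+)-Ipc2BOMe [from (−)-α-pinene]; BF3·OEt2; 11, −78 °C, 3 h; H2O2, pH 7 buffer, 0 °C
Reagents that add atoms: none
Why: In the Brown γ‑alkoxyallylboration the Z‑allylborane reacts through a chair Zimmerman–Traxler transition state, so Z geometry becomes the 8,9‑syn relationship, the isopinocampheyl groups from (−)-α‑pinene select the aldehyde face giving 9S (hence 8S), and O8 arrives protected while O9 stays free.

Step 8
Reactants: 17 methyl (2E,6Z)-2-[(1S,2S)-1-hydroxy-2-(methoxymethoxy)but-3-enyl]-7-iodo-6-methylhepta-2,6-dienoate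
Product: 18 methyl (2E,6Z)-2-[(1S,2S)-1-acetoxy-2-(methoxymethoxy)but-3-enyl]-7-iodo-6-methylhepta-2,6-dienoate
Conditions: Ac2O, pyridine, DMAP (cat.), CH2Cl2, 0 °C
Reagents that add atoms: acetic anhydride, CC(=O)OC(C)=O
Why: DMAP‑catalysed acylation of the only free hydroxyl installs the C9 acetate of the target without touching a stereocenter.

Step 9
Reactants: 18 methyl (2E,6Z)-2-[(1S,2S)-1-acetoxy-2-(methoxymethoxy)but-3-enyl]-7-iodo-6-methylhepta-2,6-dienoate; 19 methyl 2-(bromomethyl)acrylate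
Product: 20 methyl (2Z,4S,5S,6E,10Z)-5-acetoxy-2-(bromomethyl)-11-iodo-6-(methoxycarbonyl)-4-(methoxymethoxy)-10-methylundeca-2,6,10-trienoate
Conditions: 19 (5 equiv), second-generation Hoveyda–Grubbs catalyst (10 mol %), toluene, 60 °C
Reagents that add atoms: none
Why: In this olefin cross‑metathesis only the monosubstituted C7 vinyl group is engaged (the enoate and the iodo‑olefin are trisubstituted and inert), and coupling with the excess 1,1‑disubstituted acrylate gives, as with methacrylates, the isomer with C8 trans to the ester.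

Step 10
Reactants: 20 methyl (2Z,4S,5S,6E,10Z)-5-acetoxy-2-(bromomethyl)-11-iodo-6-(methoxycarbonyl)-4-(methoxymethoxy)-10-methylundeca-2,6,10-trienoate
Product: 21 methyl (3S,4S,5S,6E,10Z)-5-acetoxy-3-(hydroxymethyl)-11-iodo-6-(methoxycarbonyl)-4-(methoxymethoxy)-10-methyl-2-methylideneundeca-6,10-dienoate
Conditions: In powder, 37 % aq. HCHO, THF/H2O, 25 °C
Reagents that add atoms: formaldehyde, C=O
Why: In this Barbier‑type indium allylation (SE2′) the allylindium takes up formaldehyde at its γ‑carbon C7 and regenerates the acrylate methylene, while A(1,3) strain with the cis CH2In group holds C8–H in the olefin plane so that attack anti to the C9 branch gives 7S (C6 and O8 syn).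

Step 11
Reactants: 21 methyl (3S,4S,5S,6E,10Z)-5-acetoxy-3-(hydroxymethyl)-11-iodo-6-(methoxycarbonyl)-4-(methoxymethoxy)-10-methyl-2-methylideneundeca-6,10-dienoate
Product: 22 methyl (3R,4S,5S,6E,10Z)-5-acetoxy-3-formyl-11-iodo-6-(methoxycarbonyl)-4-(methoxymethoxy)-10-methyl-2-methylideneundeca-6,10-dienoate
Conditions: Dess–Martin periodinane, CH2Cl2, 0 °C, 30 min; short Florisil filtration, used at once
Reagents that add atoms: none
Why: The Dess–Martin oxidation is fast and base‑free, so it outruns lactonisation of the primary alcohol and leaves the epimerisable β,γ‑unsaturated aldehyde intact (the C7 label changes to R only through CIP priorities).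

Step 12
Reactants: 22 methyl (3R,4S,5S,6E,10Z)-5-acetoxy-3-formyl-11-iodo-6-(methoxycarbonyl)-4-(methoxymethoxy)-10-methyl-2-methylideneundeca-6,10-dienoate
Product: 24 methyl (6R,7S,8S,9S)-9-acetoxy-8-(methoxymethoxy)germacra-1(10),4,11(13)-trien-12,6-olid-14-oate (both ring olefins ring-cis), via macrocyclic chromium alkoxide 23 (not isolated)
Conditions: CrCl2 (15 equiv), NiCl2 (0.15 equiv), DMSO/THF 3:1, 0.002 M (syringe pump, 12 h), 25 °C; aq. NH4Cl; crude extract stirred with PPTS (cat.), CH2Cl2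
Reagents that add atoms: none
Why: In this Nozaki–Hiyama–Kishi macrocyclisation/lactonisation cascade the trisubstituted Z‑alkenyl iodide is transferred to chromium with retention, adds to the aldehyde in the Felkin–Anh sense (C8 branch anti to the incoming carbon) to set 6R while closing the little‑strained cis,cis‑cyclodeca‑1,5‑diene, and the chromium alkoxide, placed 1,4 to the acrylate ester, then expels methoxide to give the trans‑fused α‑methylene‑γ‑lactone.

Step 13
Reactants: 24 methyl (6R,7S,8S,9S)-9-acetoxy-8-(methoxymethoxy)germacra-1(10),4,11(13)-trien-12,6-olid-14-oate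
Product: 26 methyl (6R,7R,8S,9S)-9-acetoxy-8-hydroxygermacra-1(10),4,11(13)-trien-12,6-olid-14-oate (same spatial arrangement; the C7 label changes by CIP only), via bromomethyl ether 25 (not isolated)
Conditions: Me2BBr, CH2Cl2, −78 °C; sat. aq. NaHCO3/THF
Reagents that add atoms: none
Why: In this Guindon‑type Lewis‑acid acetal cleavage Me2BBr ionises only the acetal C–O bond at −78 °C and the bromomethyl ether hydrolyses on quench, so esters, lactone, olefins and stereocenters are untouched.

Step 14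
Reactants: 26 methyl (6R,7R,8S,9S)-9-acetoxy-8-hydroxygermacra-1(10),4,11(13)-trien-12,6-olid-14-oate
Product: 27 methyl (6R,7S,8S,9S)-9-acetoxy-8-(methacryloyloxy)germacra-1(10),4,11(13)-trien-12,6-olid-14-oate (15-deoxy target)
Conditions: methacrylic anhydride, Et3N, DMAP (cat.), CH2Cl2, 0 °C
Reagents that add atoms: methacrylic anhydride, C=C(C)C(=O)OC(=O)C(C)=C
Why: DMAP‑catalysed acylation of the only free hydroxyl (8β‑OH) installs the methacrylate faster than translactonisation can occur.

Step 15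
Reactants: 27 methyl (6R,7S,8S,9S)-9-acetoxy-8-(methacryloyloxy)germacra-1(10),4,11(13)-trien-12,6-olid-14-oate
Product: 28 CNP0179134.2 (15-hydroxy compound; target)
Conditions: SeO2 (0.5 equiv), t-BuOOH (3 equiv), CH2Cl2, 0 to 25 °C
Reagents that add atoms: selenium dioxide (oxygen carrier), O=[Se]=O; tert-butyl hydroperoxide (terminal oxidant), CC(C)(C)OO
Why: Riley/Sharpless–Umbreit allylic oxidation (ene reaction, then [2,3]-shift) attacks only the one electron‑rich olefin C4=C5 and, by the usual E rule, the methyl group trans to C6, giving the C15 alcohol with the olefin geometry retained.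

## Compound list

1 | 2-(2-bromoethyl)-1,3-dioxolane | BrCCC1OCCO1 | starting material
2 | propyne | CC#C | starting material
3 | [2-(1,3-dioxolan-2-yl)ethyl]magnesium bromide | Br[Mg]CCC1OCCO1 | intermediate
4 | [2-(1,3-dioxolan-2-yl)ethyl]copper | [Cu]CCC1OCCO1 | intermediate
5 | [(1Z)-4-(1,3-dioxolan-2-yl)-2-methylbut-1-enyl]copper | [Cu]/C=C(/C)CCC1OCCO1 | intermediate
6 | 2-[(3Z)-4-iodo-3-methylbut-3-enyl]-1,3-dioxolane | I/C=C(/C)CCC1OCCO1 | intermediate
7 | (4Z)-5-iodo-4-methylpent-4-enal | I/C=C(/C)CCC=O | intermediate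
8 | methyl acrylate | C=CC(=O)OC | starting material
9 | methyl (6Z)-3-hydroxy-7-iodo-6-methyl-2-methylidenehept-6-enoate (racemic) | I/C=C(/C)CCC(O)C(=C)C(=O)OC | intermediate
10 | methyl (2Z,6Z)-2-(bromomethyl)-7-iodo-6-methylhepta-2,6-dienoate | I/C=C(/C)CC/C=C(/C(=O)OC)CBr | intermediate
11 | methyl (2E,6Z)-2-formyl-7-iodo-6-methylhepta-2,6-dienoate | I/C=C(/C)CC/C=C(/C(=O)OC)C=O | intermediate
12 | allyl alcohol | C=CCO | starting material
13 | dimethoxymethane | COCOC | starting material
14 | 3-(methoxymethoxy)prop-1-ene | C=CCOCOC | intermediate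
15 | (Z)-3-(methoxymethoxy)allyllithium | [Li]C/C=C\OCOC | intermediate
16 | [(2Z)-3-(methoxymethoxy)prop-2-enyl]bis(isopinocampheyl)borane, Ipc from (−)-α-pinene | COCO/C=C\CB([C@H]1C[C@H]2C[C@@H]([C@@H]1C)C2(C)C)[C@H]1C[C@H]2C[C@@H]([C@@H]1C)C2(C)C | intermediate
17 | methyl (2E,6Z)-2-[(1S,2S)-1-hydroxy-2-(methoxymethoxy)but-3-enyl]-7-iodo-6-methylhepta-2,6-dienoate | I/C=C(/C)CC/C=C(/C(=O)OC)[C@H](O)[C@@H](OCOC)C=C | intermediate
18 | methyl (2E,6Z)-2-[(1S,2S)-1-acetoxy-2-(methoxymethoxy)but-3-enyl]-7-iodo-6-methylhepta-2,6-dienoate | I/C=C(/C)CC/C=C(/C(=O)OC)[C@H](OC(C)=O)[C@@H](OCOC)C=C | intermediate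
19 | methyl 2-(bromomethyl)acrylate | C=C(CBr)C(=O)OC | starting material
20 | methyl (2Z,4S,5S,6E,10Z)-5-acetoxy-2-(bromomethyl)-11-iodo-6-(methoxycarbonyl)-4-(methoxymethoxy)-10-methylundeca-2,6,10-trienoate | I/C=C(/C)CC/C=C(/C(=O)OC)[C@H](OC(C)=O)[C@@H](OCOC)/C=C(/C(=O)OC)CBr | intermediate
21 | methyl (3S,4S,5S,6E,10Z)-5-acetoxy-3-(hydroxymethyl)-11-iodo-6-(methoxycarbonyl)-4-(methoxymethoxy)-10-methyl-2-methylideneundeca-6,10-dienoate | I/C=C(/C)CC/C=C(/C(=O)OC)[C@H](OC(C)=O)[C@@H](OCOC)[C@H](CO)C(=C)C(=O)OC | intermediate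
22 | methyl (3R,4S,5S,6E,10Z)-5-acetoxy-3-formyl-11-iodo-6-(methoxycarbonyl)-4-(methoxymethoxy)-10-methyl-2-methylideneundeca-6,10-dienoate | I/C=C(/C)CC/C=C(/C(=O)OC)[C@H](OC(C)=O)[C@@H](OCOC)[C@H](C=O)C(=C)C(=O)OC | intermediate
23 | ten-membered carbocycle, C6 dichlorochromium alkoxide, C7 1-(methoxycarbonyl)vinyl (configuration as in 24) | COCO[C@H]1[C@@H](C(=C)C(=O)OC)[C@H](O[Cr](Cl)Cl)/C=C(/C)CC/C=C(/C(=O)OC)[C@@H]1OC(C)=O | intermediate
24 | methyl (6R,7S,8S,9S)-9-acetoxy-8-(methoxymethoxy)germacra-1(10),4,11(13)-trien-12,6-olid-14-oate | COCO[C@H]1[C@H]2C(=C)C(=O)O[C@@H]2/C=C(/C)CC/C=C(/C(=O)OC)[C@@H]1OC(C)=O | intermediate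
25 | 8-O-(bromomethyl) ether of 26 | BrCO[C@H]1[C@H]2C(=C)C(=O)O[C@@H]2/C=C(/C)CC/C=C(/C(=O)OC)[C@@H]1OC(C)=O | intermediate
26 | methyl (6R,7R,8S,9S)-9-acetoxy-8-hydroxygermacra-1(10),4,11(13)-trien-12,6-olid-14-oate | O[C@H]1[C@H]2C(=C)C(=O)O[C@@H]2/C=C(/C)CC/C=C(/C(=O)OC)[C@@H]1OC(C)=O | intermediate
27 | methyl (6R,7S,8S,9S)-9-acetoxy-8-(methacryloyloxy)germacra-1(10),4,11(13)-trien-12,6-olid-14-oate | C=C(C)C(=O)O[C@H]1[C@H]2C(=C)C(=O)O[C@@H]2/C=C(/C)CC/C=C(/C(=O)OC)[C@@H]1OC(C)=O | intermediate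
28 | CNP0179134.2 | C=C(C)C(=O)O[C@H]1[C@H]2C(=C)C(=O)O[C@@H]2/C=C(/CO)CC/C=C(/C(=O)OC)[C@@H]1OC(C)=O | target

## Step count and risks

Total step count: 15. Longest linear sequence: 14 (steps 1–5 and 7–15).

**Step 12 (key step).**
- Aldehyde 22 can epimerise or slide into conjugation.
- Ten‑ring closure competes with dimerisation.
- Zerovalent nickel could touch the C9 allylic acetate.

The fallback sets out from 22 and comes back at 24. It moves the ring closure to a metathesis at C4=C5.
- Vinylmagnesium bromide with CeCl3 at −78 °C adds to 22 in the Felkin sense, and the alkoxide lactonises on warming to the γ‑vinyl α‑methylene lactone F3.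
- Radical hydrodeiodination with (Me3Si)3SiH and Et3B/air turns the iodo‑olefin into the isopropenyl lactone F4.
- Ring‑closing metathesis with the second‑generation Grubbs catalyst at 0.001 M joins the C6 vinyl and the isopropenyl group to give 24. The ring size enforces the ring‑cis trisubstituted olefin.

**Step 9.** Cross‑metathesis of an allylically oxygenated olefin with a bromomethyl acrylate may be slow, or may degrade the allylic bromide. The fallback sets out from 18 and comes back at 20.
- OsO4 (cat.)/NaIO4 cleaves only the terminal vinyl group to the α‑(methoxymethoxy) aldehyde F1.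
- A Baylis–Hillman reaction with 8 and DABCO gives the adduct F2, whose carbinol epimers are inconsequential.
- PBr3 converts F2 by SN2′ into 20.

**Step 15.** Late allylic oxidation may over‑oxidise to the enal or attack C3 or C6. The fallback sets out from 27 and comes back at 28.
- PhSeCl‑catalysed ene‑type chlorination with NCS gives the rearranged 5‑chloro‑4(15)‑ene F5. The C5 epimers are inconsequential.
- Sodium formate with Bu4NBr in DMF displaces chloride by SN2′ at the unhindered C15 terminus, restoring C4=C5 and giving the 15‑formate F6.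
- Brief NaHCO3/MeOH methanolysis at 0 °C removes only the formate to give 28.

## Further compounds

F1 | step 9 | methyl (2E,6Z)-2-[(1S,2R)-1-acetoxy-2-(methoxymethoxy)-3-oxopropyl]-7-iodo-6-methylhepta-2,6-dienoate | I/C=C(/C)CC/C=C(/C(=O)OC)[C@H](OC(C)=O)[C@@H](OCOC)C=O
F2 | step 9 | Baylis–Hillman adduct of F1 with methyl acrylate (C7 carbinol epimers) | I/C=C(/C)CC/C=C(/C(=O)OC)[C@H](OC(C)=O)[C@@H](OCOC)C(O)C(=C)C(=O)OC
F3 | step 12 | acyclic 6-vinyl α-methylene-γ-lactone bearing the Z-iodo-olefin chain | I/C=C(/C)CC/C=C(/C(=O)OC)[C@H](OC(C)=O)[C@@H](OCOC)[C@@H]1[C@@H](C=C)OC(=O)C1=C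
F4 | step 12 | acyclic 6-vinyl α-methylene-γ-lactone bearing the isopropenyl chain | C=C(C)CC/C=C(/C(=O)OC)[C@H](OC(C)=O)[C@@H](OCOC)[C@@H]1[C@@H](C=C)OC(=O)C1=C
F5 | step 15 | 5-chloro-4(15)-ene isomer derived from 27 (C5 epimers) | C=C(C)C(=O)O[C@H]1[C@H]2C(=C)C(=O)O[C@@H]2C(Cl)C(=C)CC/C=C(/C(=O)OC)[C@@H]1OC(C)=O
F6 | step 15 | 15-O-formate of 28 | C=C(C)C(=O)O[C@H]1[C@H]2C(=C)C(=O)O[C@@H]2/C=C(/COC=O)CC/C=C(/C(=O)OC)[C@@H]1OC(C)=O
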